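Retrosynthesis: cut the C4–C5′ diarylmethine bond between the 3,4-diarylchroman (unit 1) and ring B of the 3-arylchroman (unit 2); then, in unit 2, cut C3–C4 and O1–C8a of the pyran ring; unit 1 goes back through a pterocarpan and an isoflavone to a chalcone.
Forward, unit 2: alkyne 2 and acid 3 give enol ester 4, in which one event (1,3-O-to-C acyl shift, then SNAr) closes ring C of unit 2 as the flat isoflavone 6.
Enabling feature: in unit 2, C4 sits on ring-A carbon C4a and O1 on the neighbouring C8a, while C2 carries O1 and C3 carries ring B; an ester of O1 with a 2-fluoroaroyl carbon (the future C4) puts C3 next to C4, and the ketone so formed is ortho to C8a–F and activates it for closure by O1.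
Forward, unit 1: chalcone 10 gives isoflavone 12 and then (6aR,11aR)-pterocarpan 16; its C4 cation arylates C5′ of ring B of 6 and joins the halves.
End: the remaining pyranone ring is dearomatised by transfer hydrogenation, and the C4 oxygen, the benzyl ethers and the carbonate leave in one hydrogenolysis.
Stereochemistry: both C3 centres come from dynamic kinetic resolution with RuCl[(R,R)-TsDPEN](p-cymene) (catalyst control, the isoflavanone epimers funnel into one); C4 of unit 1 comes from anti attack on the cation (substrate control).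

Key step: step 3

Remark: locants follow chroman (isoflavan) numbering within each unit, with primes for ring B; compounds 1, 3, 7 and 9 are taken as catalogue chemicals.

Step 1
Reactants: 1 2-(benzyloxy)-4-methoxybenzaldehyde
Product: 2 2-(benzyloxy)-1-ethynyl-4-methoxybenzene
Conditions: MeC(O)C(N2)P(O)(OMe)2, K2CO3, MeOH, 0 °C → rt
Reagents that add atoms: dimethyl (1-diazo-2-oxopropyl)phosphonate, COP(=O)(OC)C(=[N+]=[N-])C(C)=O
Why: Seyferth–Gilbert homologation in the Ohira–Bestmann variant, in which methanolysis of the reagent gives the diazomethylphosphonate anion that turns the non-enolisable aryl aldehyde into the terminal alkyne through an alkylidene carbene and a 1,2-hydrogen shift; no stereocenter is formed.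

Step 2
Reactants: 2 2-(benzyloxy)-1-ethynyl-4-methoxybenzene; 3 4-(benzyloxy)-2-fluorobenzoic acid
Product: 4 (Z)-2-[2-(benzyloxy)-4-methoxyphenyl]ethenyl 4-(benzyloxy)-2-fluorobenzoate
Conditions: Ru(2-methylallyl)2(Ph2P(CH2)4PPh2) (2 mol %), toluene, 60 °C
Reagents that add atoms: none
Why: Ruthenium-catalysed anti-Markovnikov addition of a carboxylic acid to a terminal alkyne through a ruthenium vinylidene, whose terminal carbon takes up the carboxylate to give the (Z)-enol ester under base-free conditions that should not trigger the acyl shift; the alkene geometry does not matter for step 3 and no stereocenter is formed.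

Step 3
Reactants: 4 (Z)-2-[2-(benzyloxy)-4-methoxyphenyl]ethenyl 4-(benzyloxy)-2-fluorobenzoate
Product: 6 7-(benzyloxy)-3-[2-(benzyloxy)-4-methoxyphenyl]-4H-chromen-4-one, via formyl ketone enolate 5 (not isolated)
Conditions: 4-pyrrolidinopyridine (20 mol %), K2CO3 (2 equiv), 4 Å molecular sieves, DMF, 25 → 70 °C
Reagents that add atoms: none
Why: Proposed new method: 4-pyrrolidinopyridine adds to the ester carbonyl of 4 and expels the conjugated arylacetaldehyde enolate (a leaving group comparable to a phenoxide), whose carbon C3 then attacks the acylpyridinium carbon (the future C4), so that the O1–C4 ester tether is traded for the C3–C4 bond; O-acylation only returns 4, whereas C-acylation becomes irreversible when K2CO3 deprotonates the formyl ketone 5. The enolate oxygen O1 of 5, still on C2, then adds to C8a and fluoride leaves from the anionic σ-adduct (intramolecular SNAr, formally a 6-endo-trig addition–elimination on the C4a=C8a–F unit, a vinylogous acyl fluoride of the new C4 ketone), which closes the 4-pyranone ring. The closest known reaction types are the nucleophile-catalysed 1,3-O-to-C acyl shift of enol esters and enol carbonates (Steglich rearrangement, cyanide-catalysed rearrangement of 1,3-dione enol esters), the Baker–Venkataraman acyl transfer and the SNAr closure of 2-fluorobenzoyl 1,3-dicarbonyl compounds to chromones; the acyl shift of an aldehyde-derived β-aryl enol ester coupled to this closure is the untested part. No stereocenter is formed, because C3 becomes sp2; the flat ring is the substrate from which C3 is set in step 11, and the C4 oxygen is a helper that leaves in step 12. The step needs C- over O-acylation and closure by O1 rather than attack of an outside nucleophile on the aryl fluoride: the first is secured by the thermodynamic sink of the 1,3-dicarbonyl enolate, the second by the ortho relation of C4 and C8a on ring A, which activates the fluoride only after the acyl shift and places it in a six-membered array with O1; the benzyl ethers are inert.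

Step 4
Reactants: 7 2-hydroxy-4,5-dimethoxybenzaldehyde
Product: 8 2-(benzyloxy)-4,5-dimethoxybenzaldehyde
Conditions: BnBr, K2CO3, DMF, 50 °C
Reagents that add atoms: benzyl bromide, BrCc1ccccc1
Why: Williamson etherification of the phenol, which is hydrogen-bonded to the ortho aldehyde and therefore alkylated in warm DMF; no stereocenter is formed.

Step 5
Reactants: 8 2-(benzyloxy)-4,5-dimethoxybenzaldehyde; 9 1-[4-(benzyloxy)-2-hydroxyphenyl]ethan-1-one
Product: 10 (E)-1-[4-(benzyloxy)-2-hydroxyphenyl]-3-[2-(benzyloxy)-4,5-dimethoxyphenyl]prop-2-en-1-one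
Conditions: KOH (50% aq.), EtOH, rt
Reagents that add atoms: none
Why: Claisen–Schmidt (crossed aldol) condensation of the methyl ketone with the non-enolisable aldehyde, where dehydration should give the (E)-chalcone under thermodynamic control and the benzyl ethers are inert to base.

Step 6
Reactants: 10 (E)-1-[4-(benzyloxy)-2-hydroxyphenyl]-3-[2-(benzyloxy)-4,5-dimethoxyphenyl]prop-2-en-1-one
Product: 12 7-(benzyloxy)-3-[2-(benzyloxy)-4,5-dimethoxyphenyl]-4H-chromen-4-one, via dimethyl acetal 11 (not isolated)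
Conditions: Tl(NO3)3·3H2O, MeOH–CH(OMe)3, rt; then 10% HCl, 50 °C
Reagents that add atoms: none
Why: Oxidative 1,2-aryl migration of a chalcone with thallium trinitrate, in which the electron-rich ring B moves from C-β to C-α as thallium leaves to give the β-keto acetal 11, followed by acid-induced closure of the 2-hydroxyl group of ring A on the acetal carbon and loss of methanol to the isoflavone; the racemic centre of 11 becomes sp2.

Step 7
Reactants: 12 7-(benzyloxy)-3-[2-(benzyloxy)-4,5-dimethoxyphenyl]-4H-chromen-4-one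
Product: 13 7-hydroxy-3-(2-hydroxy-4,5-dimethoxyphenyl)-4H-chromen-4-one
Conditions: H2 (1 atm), 10% Pd/C, THF–MeOH, rt
Reagents that add atoms: none
Why: Hydrogenolysis of the two aryl benzyl ethers over palladium, where any over-reduction of the chromone C2=C3 bond would only give isoflavanone 14, the intermediate of step 8.

Step 8
Reactants: 13 7-hydroxy-3-(2-hydroxy-4,5-dimethoxyphenyl)-4H-chromen-4-one
Product: 16 (6aR,11aR)-8,9-dimethoxy-6a,11a-dihydro-6H-[1]benzofuro[3,2-c]chromen-3-ol, via isoflavanone 14 (not isolated), via cis-isoflavan-4-ol 15 (not isolated)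
Conditions: RuCl[(R,R)-TsDPEN](p-cymene) (2 mol %), HCO2H–Et3N (5:2), DMF, 40 °C; then 2 M HCl, THF, rt
Reagents that add atoms: none
Why: Asymmetric transfer hydrogenation cascade of the type used to turn 2′-hydroxyisoflavones into pterocarpans: conjugate reduction gives the racemic, rapidly enolising isoflavanone 14, the (R,R)-catalyst should then reduce only the (3R)-ketone from the face opposite the aryl group (dynamic kinetic resolution, catalyst control at C4, cis by approach anti to the aryl group) to the (3R,4R)-diol 15, and acid ionises the para-hydroxybenzylic C4–OH so that the 2′-OH closes the cis-fused dihydrobenzofuran of 16.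

Step 9
Reactants: 16 (6aR,11aR)-8,9-dimethoxy-6a,11a-dihydro-6H-[1]benzofuro[3,2-c]chromen-3-ol
Product: 17 benzyl (6aR,11aR)-8,9-dimethoxy-6a,11a-dihydro-6H-[1]benzofuro[3,2-c]chromen-3-yl carbonate
Conditions: CbzCl, K2CO3, acetone, 0 °C → rt
Reagents that add atoms: benzyl chloroformate, O=C(Cl)OCc1ccccc1
Why: Acylation of the single phenol to an aryl benzyl carbonate, which lowers the nucleophilicity of ring A of the pterocarpan for step 10 and leaves in step 12; the stereocenters are untouched.

Step 10
Reactants: 17 benzyl (6aR,11aR)-8,9-dimethoxy-6a,11a-dihydro-6H-[1]benzofuro[3,2-c]chromen-3-yl carbonate; 6 7-(benzyloxy)-3-[2-(benzyloxy)-4-methoxyphenyl]-4H-chromen-4-one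
Product: 18 benzyl (3R,4S)-4-{4-(benzyloxy)-5-[7-(benzyloxy)-4-oxo-4H-chromen-3-yl]-2-methoxyphenyl}-3-(2-hydroxy-4,5-dimethoxyphenyl)chroman-7-yl carbonate
Conditions: BF3·OEt2 (3 equiv), 6 (1.5 equiv), CH2Cl2, −40 → 0 °C
Reagents that add atoms: none
Why: Friedel–Crafts alkylation in which BF3 opens the benzylic C11a–O bond of the pterocarpan to a C4 cation stabilised by the ortho ring oxygen, and C5′ of ring B of 6 (para to OBn, ortho to OMe, while ring A of 6 is deactivated by the chromone carbonyl) attacks from the face opposite the C3 aryl group, so that the C3 configuration is kept and the new C4 centre should be set trans (3R,4S) by substrate control.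

Step 11
Reactants: 18 benzyl (3R,4S)-4-{4-(benzyloxy)-5-[7-(benzyloxy)-4-oxo-4H-chromen-3-yl]-2-methoxyphenyl}-3-(2-hydroxy-4,5-dimethoxyphenyl)chroman-7-yl carbonate
Product: 20 benzyl (3R,4S)-4-{4-(benzyloxy)-5-[(3R,4R)-7-(benzyloxy)-4-hydroxychroman-3-yl]-2-methoxyphenyl}-3-(2-hydroxy-4,5-dimethoxyphenyl)chroman-7-yl carbonate, via isoflavanone 19 (not isolated)
Conditions: RuCl[(R,R)-TsDPEN](p-cymene) (5 mol %), HCO2H–Et3N (5:2), DMF, 40 °C
Reagents that add atoms: none
Why: Same transfer hydrogenation cascade as in step 8, in which conjugate reduction gives 19, its two epimers at the new C3 interconvert through the enol, and the (R,R)-catalyst should funnel them into the cis-(3R,4R)-alcohol under catalyst control (dynamic kinetic resolution), the remote stereocenters of unit 1 having little influence.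

Step 12
Reactants: 20 benzyl (3R,4S)-4-{4-(benzyloxy)-5-[(3R,4R)-7-(benzyloxy)-4-hydroxychroman-3-yl]-2-methoxyphenyl}-3-(2-hydroxy-4,5-dimethoxyphenyl)chroman-7-yl carbonate
Product: 21 (3R,4S)-4-{4-hydroxy-5-[(3R)-7-hydroxychroman-3-yl]-2-methoxyphenyl}-3-(2-hydroxy-4,5-dimethoxyphenyl)chroman-7-ol
Conditions: H2 (1 atm), 10% Pd/C, EtOAc–EtOH, AcOH (5 equiv), rt
Reagents that add atoms: none
Why: Hydrogenolysis over palladium should remove both benzyl ethers, the benzyl carbonate (as toluene and CO2) and the para-oxygenated benzylic C4–OH of unit 2, whose oxygen has served only as activating group and stereochemical relay; C3 of unit 2 bears no C–O bond and keeps its (R) configuration, and the diarylmethine C4–H of unit 1 is not cleaved.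

Compound list
1 | 2-(benzyloxy)-4-methoxybenzaldehyde | COc1ccc(C=O)c(OCc2ccccc2)c1 | starting material
2 | 2-(benzyloxy)-1-ethynyl-4-methoxybenzene | COc1ccc(C#C)c(OCc2ccccc2)c1 | intermediate
3 | 4-(benzyloxy)-2-fluorobenzoic acid | OC(=O)c1ccc(OCc2ccccc2)cc1F | starting material
4 | (Z)-2-[2-(benzyloxy)-4-methoxyphenyl]ethenyl 4-(benzyloxy)-2-fluorobenzoate | COc1ccc(/C=C\OC(=O)c2ccc(OCc3ccccc3)cc2F)c(OCc2ccccc2)c1 | intermediate
5 | 1-[4-(benzyloxy)-2-fluorophenyl]-2-[2-(benzyloxy)-4-methoxyphenyl]-3-hydroxyprop-2-en-1-one (enol form of the formyl ketone, present as its potassium enolate, geometry mobile) | COc1ccc(C(=CO)C(=O)c2ccc(OCc3ccccc3)cc2F)c(OCc2ccccc2)c1 | intermediate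
6 | 7-(benzyloxy)-3-[2-(benzyloxy)-4-methoxyphenyl]-4H-chromen-4-one | COc1ccc(-c2coc3cc(OCc4ccccc4)ccc3c2=O)c(OCc2ccccc2)c1 | intermediate
7 | 2-hydroxy-4,5-dimethoxybenzaldehyde | COc1cc(O)c(C=O)cc1OC | starting material
8 | 2-(benzyloxy)-4,5-dimethoxybenzaldehyde | COc1cc(OCc2ccccc2)c(C=O)cc1OC | intermediate
9 | 1-[4-(benzyloxy)-2-hydroxyphenyl]ethan-1-one | CC(=O)c1ccc(OCc2ccccc2)cc1O | starting material
10 | (E)-1-[4-(benzyloxy)-2-hydroxyphenyl]-3-[2-(benzyloxy)-4,5-dimethoxyphenyl]prop-2-en-1-one | COc1cc(OCc2ccccc2)c(/C=C/C(=O)c2ccc(OCc3ccccc3)cc2O)cc1OC | intermediate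
11 | 1-[4-(benzyloxy)-2-hydroxyphenyl]-2-[2-(benzyloxy)-4,5-dimethoxyphenyl]-3,3-dimethoxypropan-1-one (racemic) | COc1cc(OCc2ccccc2)c(C(C(OC)OC)C(=O)c2ccc(OCc3ccccc3)cc2O)cc1OC | intermediate
12 | 7-(benzyloxy)-3-[2-(benzyloxy)-4,5-dimethoxyphenyl]-4H-chromen-4-one | COc1cc(OCc2ccccc2)c(-c2coc3cc(OCc4ccccc4)ccc3c2=O)cc1OC | intermediate
13 | 7-hydroxy-3-(2-hydroxy-4,5-dimethoxyphenyl)-4H-chromen-4-one | COc1cc(O)c(-c2coc3cc(O)ccc3c2=O)cc1OC | intermediate
14 | 7-hydroxy-3-(2-hydroxy-4,5-dimethoxyphenyl)chroman-4-one (racemic, C3 epimerising) | COc1cc(O)c(C2COc3cc(O)ccc3C2=O)cc1OC | intermediate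
15 | (3R,4R)-3-(2-hydroxy-4,5-dimethoxyphenyl)chromane-4,7-diol (cis) | COc1cc(O)c([C@@H]2COc3cc(O)ccc3[C@@H]2O)cc1OC | intermediate
16 | (6aR,11aR)-8,9-dimethoxy-6a,11a-dihydro-6H-[1]benzofuro[3,2-c]chromen-3-ol (3-hydroxy-8,9-dimethoxypterocarpan) | COc1cc2c(cc1OC)[C@@H]1COc3cc(O)ccc3[C@@H]1O2 | intermediate
17 | benzyl (6aR,11aR)-8,9-dimethoxy-6a,11a-dihydro-6H-[1]benzofuro[3,2-c]chromen-3-yl carbonate | COc1cc2c(cc1OC)[C@@H]1COc3cc(OC(=O)OCc4ccccc4)ccc3[C@@H]1O2 | intermediate
18 | benzyl (3R,4S)-4-{4-(benzyloxy)-5-[7-(benzyloxy)-4-oxo-4H-chromen-3-yl]-2-methoxyphenyl}-3-(2-hydroxy-4,5-dimethoxyphenyl)chroman-7-yl carbonate | COc1cc(O)c([C@@H]2COc3cc(OC(=O)OCc4ccccc4)ccc3[C@H]2c2cc(-c3coc4cc(OCc5ccccc5)ccc4c3=O)c(OCc3ccccc3)cc2OC)cc1OC | intermediate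
19 | benzyl (3R,4S)-4-{4-(benzyloxy)-5-[7-(benzyloxy)-4-oxochroman-3-yl]-2-methoxyphenyl}-3-(2-hydroxy-4,5-dimethoxyphenyl)chroman-7-yl carbonate (both epimers at C3 of the chromanone, interconverting) | COc1cc(O)c([C@@H]2COc3cc(OC(=O)OCc4ccccc4)ccc3[C@H]2c2cc(C3COc4cc(OCc5ccccc5)ccc4C3=O)c(OCc3ccccc3)cc2OC)cc1OC | intermediate
20 | benzyl (3R,4S)-4-{4-(benzyloxy)-5-[(3R,4R)-7-(benzyloxy)-4-hydroxychroman-3-yl]-2-methoxyphenyl}-3-(2-hydroxy-4,5-dimethoxyphenyl)chroman-7-yl carbonate | COc1cc(O)c([C@@H]2COc3cc(OC(=O)OCc4ccccc4)ccc3[C@H]2c2cc([C@@H]3COc4cc(OCc5ccccc5)ccc4[C@@H]3O)c(OCc3ccccc3)cc2OC)cc1OC | intermediate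
21 | (3R,4S)-4-{4-hydroxy-5-[(3R)-7-hydroxychroman-3-yl]-2-methoxyphenyl}-3-(2-hydroxy-4,5-dimethoxyphenyl)chroman-7-ol | COc1cc(O)c([C@@H]2COc3cc(O)ccc3[C@H]2c2cc([C@@H]3COc4cc(O)ccc4C3)c(O)cc2OC)cc1OC | target

Total step count: 12. Longest linear sequence: 9 steps (steps 4 to 12, from 7); the other branch (steps 1 to 3) joins in step 10.

Steps most likely to fail

Step 3. The acyl transfer may stall: the acylpyridinium–enolate pair can collapse back to 4, adventitious water can cleave the ester to 3 and the arylacetaldehyde, and 5 can lose its formyl group by retro-Claisen cleavage before the ring closes. The fallback uses known chemistry, sets out from 1 and comes back at 6. Claisen–Schmidt condensation of 1 with ketone 9 (KOH, EtOH) should give (E)-1-[4-(benzyloxy)-2-hydroxyphenyl]-3-[2-(benzyloxy)-4-methoxyphenyl]prop-2-en-1-one F1. Oxidative 1,2-aryl shift with Tl(NO3)3·3H2O in MeOH–CH(OMe)3 should give 1-[4-(benzyloxy)-2-hydroxyphenyl]-2-[2-(benzyloxy)-4-methoxyphenyl]-3,3-dimethoxypropan-1-one F2, and warm dilute HCl in MeOH closes F2 to 6. In this variant the C3–C4 bond is brought in with the acetyl group of 9, ring B reaches C3 by migration, and O1 closes on the acetal carbon instead of on the arene.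

Step 10. Ionisation of the carbonate-deactivated pterocarpan may be slow, so that loss of the C3 proton from the cation (to the isoflav-3-ene) and reprotonation erode the C3 configuration; attack syn to the C3 aryl group would lower the trans selectivity. The fallback sets out from the free phenol 16 and from 6 and comes back at 21. With a weak Brønsted acid ((PhO)2P(O)OH, 10 mol %) in (CF3)2CHOH–CH2Cl2 at 0 °C, 6 in threefold excess and slow addition of 16, the ring should open through the para-quinone methide of ring A at lower acidity, and selectivity then rests on stoichiometry instead of on electronic deactivation. This should give (3R,4S)-4-{4-(benzyloxy)-5-[7-(benzyloxy)-4-oxo-4H-chromen-3-yl]-2-methoxyphenyl}-3-(2-hydroxy-4,5-dimethoxyphenyl)chroman-7-ol F3. The transfer hydrogenation of step 11 then leads through (3R,4S)-4-{4-(benzyloxy)-5-[7-(benzyloxy)-4-oxochroman-3-yl]-2-methoxyphenyl}-3-(2-hydroxy-4,5-dimethoxyphenyl)chroman-7-ol F4 to (3R,4S)-4-{4-(benzyloxy)-5-[(3R,4R)-7-(benzyloxy)-4-hydroxychroman-3-yl]-2-methoxyphenyl}-3-(2-hydroxy-4,5-dimethoxyphenyl)chroman-7-ol F5, and hydrogenolysis as in step 12 gives 21.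

Step 11. Conjugate reduction of the hindered chromone of 18 may be incomplete, or the catalyst may be slowed by the free phenol, which would leave mixtures of 18, 19 and 20. The fallback sets out from 6 and comes back at 19. Conjugate reduction of 6 with LiBH(s-Bu)3 (THF, −78 °C) should give racemic 7-(benzyloxy)-3-[2-(benzyloxy)-4-methoxyphenyl]chroman-4-one F6. F6 is coupled with 17 under the conditions of step 10 (its ring A is deactivated by the aryl ketone) to give 19 as an isolated ketone, and the dynamic kinetic resolution with the same catalyst is then run on the ketone alone to reach 20.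

Further compounds
F1 | step 3 | (E)-1-[4-(benzyloxy)-2-hydroxyphenyl]-3-[2-(benzyloxy)-4-methoxyphenyl]prop-2-en-1-one | COc1ccc(/C=C/C(=O)c2ccc(OCc3ccccc3)cc2O)c(OCc2ccccc2)c1
F2 | step 3 | 1-[4-(benzyloxy)-2-hydroxyphenyl]-2-[2-(benzyloxy)-4-methoxyphenyl]-3,3-dimethoxypropan-1-one (racemic) | COc1ccc(C(C(OC)OC)C(=O)c2ccc(OCc3ccccc3)cc2O)c(OCc2ccccc2)c1
F3 | step 10 | (3R,4S)-4-{4-(benzyloxy)-5-[7-(benzyloxy)-4-oxo-4H-chromen-3-yl]-2-methoxyphenyl}-3-(2-hydroxy-4,5-dimethoxyphenyl)chroman-7-ol | COc1cc(O)c([C@@H]2COc3cc(O)ccc3[C@H]2c2cc(-c3coc4cc(OCc5ccccc5)ccc4c3=O)c(OCc3ccccc3)cc2OC)cc1OC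
F4 | step 10 | (3R,4S)-4-{4-(benzyloxy)-5-[7-(benzyloxy)-4-oxochroman-3-yl]-2-methoxyphenyl}-3-(2-hydroxy-4,5-dimethoxyphenyl)chroman-7-ol (both epimers at C3 of the chromanone) | COc1cc(O)c([C@@H]2COc3cc(O)ccc3[C@H]2c2cc(C3COc4cc(OCc5ccccc5)ccc4C3=O)c(OCc3ccccc3)cc2OC)cc1OC
F5 | step 10 | (3R,4S)-4-{4-(benzyloxy)-5-[(3R,4R)-7-(benzyloxy)-4-hydroxychroman-3-yl]-2-methoxyphenyl}-3-(2-hydroxy-4,5-dimethoxyphenyl)chroman-7-ol | COc1cc(O)c([C@@H]2COc3cc(O)ccc3[C@H]2c2cc([C@@H]3COc4cc(OCc5ccccc5)ccc4[C@@H]3O)c(OCc3ccccc3)cc2OC)cc1OC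
F6 | step 11 | 7-(benzyloxy)-3-[2-(benzyloxy)-4-methoxyphenyl]chroman-4-one (racemic) | COc1ccc(C2COc3cc(OCc4ccccc4)ccc3C2=O)c(OCc2ccccc2)c1
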